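**Plan**

- Retrosynthesis: the six phenols are traced back to methyl ethers, the C5–vinyl bond is cut (Heck), then the dihydrofuran ring is opened at C2–C3 and O1–C2, which removes C2 as a one-carbon unit.
- Enabling feature: in the dihydrobenzofuran ring (O1, C2, C3, C3a, C7a), C2 is a benzylic CH bonded to O1 and C3. O1–C7a–C3a–C3 can therefore come from an o-quinone methide (four atoms) and C2, with its 3,4-dioxygenated aryl group, from a benzylidene sulfonium ylide (one atom).
- Forward: Grignard addition and sulfinate exchange give the quinone methide precursor; a C2-symmetric thiolane is made from a chiral diol and benzylated; a base-mediated (4+1) annulation closes the only new ring; Heck coupling adds the styryl arm; BBr3 frees the phenols.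
- Stereochemistry: C2 and C3 are both set in the annulation, trans from the betaine geometry at ring closure and absolute sense from the (2S,5S)-thiolane, whose centres come from (2R,5R)-hexane-2,5-diol by double inversion. The E-alkene comes from the Heck β-hydride elimination.

Key step: step 7

Assumption: the sense of induction is taken from the known benzylidene transfer of this thiolane to aldehydes, where the (2R,5R)-sulfide gives (S,S)-stilbene oxide. With the same ylide face and inversion at the ylide carbon, the different CIP ranking at C2 (O1 > aryl > C3) means the (2S,5S)-sulfide should lead to the (2S,3S) ring. If the sense proves opposite, the enantiomeric sulfide from (2S,5S)-hexane-2,5-diol would be used in the same way.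

**Route**

Step 1
Reactants: 1 5-bromosalicylaldehyde; 2 1-bromo-3,5-dimethoxybenzene
Product: 4 racemic 4-bromo-2-[(3,5-dimethoxyphenyl)(hydroxy)methyl]phenol, via 3,5-dimethoxyphenylmagnesium bromide 3 (not isolated)
Conditions: 2 (2.3 equiv), Mg, I2 (cat.), THF, reflux; then 1, THF, 0 °C to rt; aq NH4Cl
Reagents that add atoms: none
Why: Grignard formation and 1,2-addition to the aldehyde, in which the first equivalent of 3 is consumed by the phenol, the second adds to the magnesium phenoxide aldehyde, and the aryl bromide of 1 does not exchange with an arylmagnesium halide at 0 °C; the carbinol centre is racemic and is erased later.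

Step 2
Reactants: 4 racemic 4-bromo-2-[(3,5-dimethoxyphenyl)(hydroxy)methyl]phenol
Product: 5 racemic 4-bromo-2-[(3,5-dimethoxyphenyl)(4-methylbenzenesulfonyl)methyl]phenol
Conditions: p-TolSO2H (1.5 equiv), CH2Cl2, rt
Reagents that add atoms: p-toluenesulfinic acid, Cc1ccc(S(=O)O)cc1
Why: acid-promoted SN1-type substitution of an o-hydroxybenzhydrol, in which the sulfinic acid ionises the benzylic alcohol (assisted by the ortho hydroxyl) and the sulfinate captures the cation at sulfur to give a bench-stable sulfone.

Step 3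
Reactants: 6 (2R,5R)-hexane-2,5-diol
Product: 7 (2R,5R)-hexane-2,5-diyl dimethanesulfonate
Conditions: MsCl (2.4 equiv), Et3N, CH2Cl2, −20 to 0 °C
Reagents that add atoms: methanesulfonyl chloride, CS(=O)(=O)Cl
Why: standard O-mesylation, which leaves the C–O bonds and therefore both stereocentres untouched.

Step 4
Reactants: 7 (2R,5R)-hexane-2,5-diyl dimethanesulfonate
Product: 8 (2S,5S)-2,5-dimethylthiolane
Conditions: Na2S·9H2O, EtOH, rt; pentane extraction, distillation
Reagents that add atoms: sodium sulfide, [Na+].[Na+].[S-2]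
Why: double SN2 thioetherification (intermolecular displacement, then 5-exo-tet closure by the thiolate) inverts both carbinol carbons and should convert the (2R,5R) dimesylate into the trans, C2-symmetric (2S,5S) thiolane.

Step 5
Reactants: 9 3,4-dimethoxybenzyl alcohol
Product: 10 4-(bromomethyl)-1,2-dimethoxybenzene
Conditions: PBr3 (0.4 equiv), Et2O, 0 °C; used at once
Reagents that add atoms: phosphorus tribromide, BrP(Br)Br
Why: alcohol-to-bromide substitution with PBr3 via the bromophosphite ester, fast at 0 °C for an electron-rich benzylic alcohol.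

Step 6
Reactants: 10 4-(bromomethyl)-1,2-dimethoxybenzene; 8 (2S,5S)-2,5-dimethylthiolane
Product: 11 (2S,5S)-1-[(3,4-dimethoxyphenyl)methyl]-2,5-dimethylthiolan-1-ium tetrafluoroborate
Conditions: 10 (1.2 equiv), NaBF4 (3 equiv), acetone, rt, dark; filter, triturate with Et2O
Reagents that add atoms: sodium tetrafluoroborate, [Na+].F[B-](F)(F)F
Why: S-alkylation of the thioether by the activated benzylic bromide with in situ anion metathesis, where precipitation of NaBr removes the nucleophilic counter-ion, and the equivalent lone pairs of the C2-symmetric thiolane allow only one sulfonium salt with no sulfur stereocentre.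

Step 7
Reactants: 5 racemic 4-bromo-2-[(3,5-dimethoxyphenyl)(4-methylbenzenesulfonyl)methyl]phenol; 11 (2S,5S)-1-[(3,4-dimethoxyphenyl)methyl]-2,5-dimethylthiolan-1-ium tetrafluoroborate
Product: 15 (2S,3S)-5-bromo-2-(3,4-dimethoxyphenyl)-3-(3,5-dimethoxyphenyl)-2,3-dihydro-1-benzofuran, via o-quinone methide 12 (not isolated), via sulfonium ylide 13 (not isolated), via anti betaine 14 (not isolated)
Conditions: 11 (1.3 equiv), Cs2CO3 (3 equiv), MeCN, −20 °C to rt
Reagents that add atoms: none
Why: Carbonate deprotonates the phenol of 5, which expels p-toluenesulfinate to give o-quinone methide 12 (the sulfone stereocentre disappears, and reversible sulfinate re-addition keeps free 12 low), and in parallel converts 11 into the semi-stabilised ylide 13; conjugate addition of the ylide carbon to the exocyclic carbon of 12 forms C2–C3, rearomatises the ring and gives betaine 14, whose phenoxide then displaces the thiolane at C2 with inversion to form O1–C2. The closest known reaction type is the sulfur-ylide (4+1) annulation of o-quinone methides released from 2-(sulfonylalkyl)phenols to trans-2,3-dihydrobenzofurans, combined with chiral-sulfide benzylidene transfer as in ylide epoxidation. The one new ring (O1, C2, C3, C3a, C7a) closes in a 5-exo-tet SN2 step. C2 is controlled by the thiolane, whose flanking methyl group shields one face of the ylide carbon, and inversion by O1 turns this into the 2S centre; C3 is set relative to C2, because the two aryl groups stay apart in the addition and in the anti-periplanar closure of 14, which gives the trans (3S) arrangement. The step needs C-attack of the ylide on the quinone methide to outrun quinone methide dimerisation and needs the aryl bromide to stay intact; the sulfinate reservoir, the high nucleophilicity of the ylide and the absence of any metal should secure this.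

Step 8
Reactants: 15 (2S,3S)-5-bromo-2-(3,4-dimethoxyphenyl)-3-(3,5-dimethoxyphenyl)-2,3-dihydro-1-benzofuran; 16 3,5-dimethoxystyrene
Product: 17 (2S,3S)-2-(3,4-dimethoxyphenyl)-3-(3,5-dimethoxyphenyl)-5-[(E)-2-(3,5-dimethoxyphenyl)ethenyl]-2,3-dihydro-1-benzofuran
Conditions: 16 (1.5 equiv), Pd(OAc)2 (5 mol %), P(o-tol)3 (12 mol %), Et3N, DMF, 110 °C
Reagents that add atoms: none
Why: Mizoroki–Heck coupling, in which oxidative addition of the aryl bromide to zerovalent palladium, syn-carbopalladation at the terminal alkene carbon and syn β-hydride elimination should give the E-stilbene, while C2 and C3 carry no hydrogen acidic enough for Et3N and stay as set.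

Step 9
Reactants: 17 (2S,3S)-2-(3,4-dimethoxyphenyl)-3-(3,5-dimethoxyphenyl)-5-[(E)-2-(3,5-dimethoxyphenyl)ethenyl]-2,3-dihydro-1-benzofuran
Product: 18 5-[(E)-2-[(2S,3S)-2-(3,4-dihydroxyphenyl)-3-(3,5-dihydroxyphenyl)-2,3-dihydro-1-benzofuran-5-yl]ethenyl]benzene-1,3-diol (CNP0207985.1)
Conditions: BBr3 (1 M in CH2Cl2, 12 equiv), CH2Cl2, −78 to 0 °C; then H2O, 0 °C
Reagents that add atoms: none
Why: Lewis-acid aryl methyl ether cleavage, in which bromide attacks the methyl group of each boron-complexed ether; the O1–C2 bond has no such unhindered carbon, and should it ionise, re-closure would return the more stable trans ring with C3 unchanged.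

**Compound list**

1 | 5-bromosalicylaldehyde (5-bromo-2-hydroxybenzaldehyde) | O=Cc1cc(Br)ccc1O | starting material
2 | 1-bromo-3,5-dimethoxybenzene | COc1cc(Br)cc(OC)c1 | starting material
3 | 3,5-dimethoxyphenylmagnesium bromide (formed in the flask) | COc1cc([Mg]Br)cc(OC)c1 | intermediate
4 | racemic 4-bromo-2-[(3,5-dimethoxyphenyl)(hydroxy)methyl]phenol | Oc1ccc(Br)cc1C(O)c1cc(OC)cc(OC)c1 | intermediate
5 | racemic 4-bromo-2-[(3,5-dimethoxyphenyl)(4-methylbenzenesulfonyl)methyl]phenol | Oc1ccc(Br)cc1C(c1cc(OC)cc(OC)c1)S(=O)(=O)c1ccc(C)cc1 | intermediate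
6 | (2R,5R)-hexane-2,5-diol | C[C@@H](O)CC[C@@H](C)O | starting material
7 | (2R,5R)-hexane-2,5-diyl dimethanesulfonate | C[C@@H](OS(C)(=O)=O)CC[C@@H](C)OS(C)(=O)=O | intermediate
8 | (2S,5S)-2,5-dimethylthiolane | C[C@H]1CC[C@H](C)S1 | intermediate
9 | 3,4-dimethoxybenzyl alcohol | COc1ccc(CO)cc1OC | starting material
10 | 4-(bromomethyl)-1,2-dimethoxybenzene (3,4-dimethoxybenzyl bromide) | COc1ccc(CBr)cc1OC | intermediate
11 | (2S,5S)-1-[(3,4-dimethoxyphenyl)methyl]-2,5-dimethylthiolan-1-ium tetrafluoroborate | C[C@H]1CC[C@H](C)[S+]1Cc1ccc(OC)c(OC)c1.F[B-](F)(F)F | intermediate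
12 | 4-bromo-6-[(3,5-dimethoxyphenyl)methylidene]cyclohexa-2,4-dien-1-one (o-quinone methide, formed in the flask) | O=C1C=CC(Br)=CC1=Cc1cc(OC)cc(OC)c1 | intermediate
13 | (2S,5S)-1-[(3,4-dimethoxyphenyl)methanidyl]-2,5-dimethylthiolan-1-ium (sulfonium ylide, formed in the flask) | C[C@H]1CC[C@H](C)[S+]1[CH-]c1ccc(OC)c(OC)c1 | intermediate
14 | 4-bromo-2-[(1S,2R)-2-(3,4-dimethoxyphenyl)-1-(3,5-dimethoxyphenyl)-2-[(2S,5S)-2,5-dimethylthiolan-1-ium-1-yl]ethyl]phenolate (anti betaine, formed in the flask) | [O-]c1ccc(Br)cc1[C@H](c1cc(OC)cc(OC)c1)[C@H](c1ccc(OC)c(OC)c1)[S+]1[C@@H](C)CC[C@@H]1C | intermediate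
15 | (2S,3S)-5-bromo-2-(3,4-dimethoxyphenyl)-3-(3,5-dimethoxyphenyl)-2,3-dihydro-1-benzofuran | Brc1ccc2c(c1)[C@H](c1cc(OC)cc(OC)c1)[C@@H](c1ccc(OC)c(OC)c1)O2 | intermediate
16 | 3,5-dimethoxystyrene | C=Cc1cc(OC)cc(OC)c1 | starting material
17 | (2S,3S)-2-(3,4-dimethoxyphenyl)-3-(3,5-dimethoxyphenyl)-5-[(E)-2-(3,5-dimethoxyphenyl)ethenyl]-2,3-dihydro-1-benzofuran | COc1cc(OC)cc(/C=C/c2ccc3c(c2)[C@H](c2cc(OC)cc(OC)c2)[C@@H](c2ccc(OC)c(OC)c2)O3)c1 | intermediate
18 | 5-[(E)-2-[(2S,3S)-2-(3,4-dihydroxyphenyl)-3-(3,5-dihydroxyphenyl)-2,3-dihydro-1-benzofuran-5-yl]ethenyl]benzene-1,3-diol | Oc1cc(O)cc(/C=C/c2ccc3c(c2)[C@H](c2cc(O)cc(O)c2)[C@@H](c2ccc(O)c(O)c2)O3)c1 | target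

**Step count and risks**

Total: 9 steps. Longest linear sequence: 6 steps (3, 4, 6, 7, 8, 9, from (2R,5R)-hexane-2,5-diol); the branch from 5-bromosalicylaldehyde is 5 steps.

Most likely to fail, in order:

1. Step 7. The ylide may discriminate its two faces less well toward a quinone methide than toward an aldehyde, and the betaine may epimerise at its acidic sulfonium α-position, so the trans product could form in low enantiomeric purity. The fallback gives up auxiliary control and resolves instead. It sets out from 10 and 5. Bromide 10 would alkylate commercial thiolane (tetrahydrothiophene) in the presence of NaBF4 in acetone to give 1-[(3,4-dimethoxyphenyl)methyl]thiolan-1-ium tetrafluoroborate F1. Annulation of F1 with 5 under Cs2CO3 in MeCN should give racemic trans-5-bromo-2-(3,4-dimethoxyphenyl)-3-(3,5-dimethoxyphenyl)-2,3-dihydro-1-benzofuran F2. Preparative chromatography on a polysaccharide chiral stationary phase would then separate the enantiomers, and the (2S,3S) fraction rejoins the route at 15.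

2. Step 9. Exhaustive cleavage of six ethers exposes the electron-rich stilbene to HBr and Lewis acid for a long time, so HBr addition, cationic cyclisation or oligomerisation at the double bond and incomplete cleavage may compete. The fallback removes the methyl groups before the alkene exists and ends with a mild methanolysis. It sets out from 15. BBr3 in CH2Cl2 would give 4-[(2S,3S)-5-bromo-3-(3,5-dihydroxyphenyl)-2,3-dihydro-1-benzofuran-2-yl]benzene-1,2-diol F3, and Ac2O/pyridine would convert it into the tetraacetate of this bromide F4. The coupling partner would come from commercial 3,5-dihydroxybenzaldehyde by Wittig methylenation with excess Ph3P=CH2 (from Ph3PCH3Br and KOt-Bu, THF). This gives 3,5-dihydroxystyrene F5, which would be acetylated without isolation to 3,5-diacetoxystyrene F6. Heck coupling of F4 with F6 (Pd(OAc)2, P(o-tol)3, Et3N, MeCN, 85 °C) should give the hexaacetate of the target F7. K2CO3 in degassed MeOH at rt, followed by acidification, returns to the route at 18.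

3. Step 8. Oxidative addition to the electron-rich aryl bromide may be slow, so catalyst decomposition and arylation at the internal alkene carbon (1,1-diarylethene) may compete at the temperature needed. The fallback builds the alkene by carbonyl olefination and sets out from 15. Bromine–lithium exchange (n-BuLi, THF, −78 °C) and a DMF quench would give (2S,3S)-2-(3,4-dimethoxyphenyl)-3-(3,5-dimethoxyphenyl)-2,3-dihydro-1-benzofuran-5-carbaldehyde F8. Horner–Wadsworth–Emmons olefination of F8 with commercial diethyl (3,5-dimethoxybenzyl)phosphonate (NaH, THF, 0 °C to rt) should give the E-alkene and returns to the route at 17.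

**Further compounds**

F1 | step 7 | 1-[(3,4-dimethoxyphenyl)methyl]thiolan-1-ium tetrafluoroborate | COc1ccc(C[S+]2CCCC2)cc1OC.F[B-](F)(F)F
F2 | step 7 | racemic trans-5-bromo-2-(3,4-dimethoxyphenyl)-3-(3,5-dimethoxyphenyl)-2,3-dihydro-1-benzofuran (both enantiomers) | Brc1ccc2c(c1)[C@H](c1cc(OC)cc(OC)c1)[C@@H](c1ccc(OC)c(OC)c1)O2.Brc1ccc2c(c1)[C@@H](c1cc(OC)cc(OC)c1)[C@H](c1ccc(OC)c(OC)c1)O2
F3 | step 9 | 4-[(2S,3S)-5-bromo-3-(3,5-dihydroxyphenyl)-2,3-dihydro-1-benzofuran-2-yl]benzene-1,2-diol | Brc1ccc2c(c1)[C@H](c1cc(O)cc(O)c1)[C@@H](c1ccc(O)c(O)c1)O2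
F4 | step 9 | (2S,3S)-2-(3,4-diacetoxyphenyl)-3-(3,5-diacetoxyphenyl)-5-bromo-2,3-dihydro-1-benzofuran | Brc1ccc2c(c1)[C@H](c1cc(OC(C)=O)cc(OC(C)=O)c1)[C@@H](c1ccc(OC(C)=O)c(OC(C)=O)c1)O2
F5 | step 9 | 3,5-dihydroxystyrene (5-ethenylbenzene-1,3-diol) | C=Cc1cc(O)cc(O)c1
F6 | step 9 | 3,5-diacetoxystyrene (5-ethenyl-1,3-phenylene diacetate) | C=Cc1cc(OC(C)=O)cc(OC(C)=O)c1
F7 | step 9 | (2S,3S)-2-(3,4-diacetoxyphenyl)-3-(3,5-diacetoxyphenyl)-5-[(E)-2-(3,5-diacetoxyphenyl)ethenyl]-2,3-dihydro-1-benzofuran | CC(=O)Oc1cc(OC(C)=O)cc(/C=C/c2ccc3c(c2)[C@H](c2cc(OC(C)=O)cc(OC(C)=O)c2)[C@@H](c2ccc(OC(C)=O)c(OC(C)=O)c2)O3)c1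
F8 | step 8 | (2S,3S)-2-(3,4-dimethoxyphenyl)-3-(3,5-dimethoxyphenyl)-2,3-dihydro-1-benzofuran-5-carbaldehyde | O=Cc1ccc2c(c1)[C@H](c1cc(OC)cc(OC)c1)[C@@H](c1ccc(OC)c(OC)c1)O2
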